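**Plan**

1. Retrosynthesis: the C8'–H of the target is traded for a helper C8'–OH, which makes the 3,7-dioxabicyclo[3.3.0]octane core C2-symmetric; both O–CH2 bonds (O7–C9' of ring A, O7'–C9 of ring B) are then cut, each back to a benzylic carbinol and the CH2 end of an oxirane.
2. The open-chain bis-epoxide diol goes back to a 2,3-dimethylidene-1,4-diol, then (C9 and C9' from ethylene) to a 1,4-diarylbut-2-yne-1,4-diol, and this to two O-benzylsyringaldehydes and one acetylene unit.
3. Forward: the chain C7–C8≡C8'–C7' is joined, C9 and C9' are added, both tetrahydrofuran rings (ring A = O, C7, C8, C8', C9'; ring B = O, C7', C8', C8, C9) close in one operation, then the helper OH and the benzyl groups are removed.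
4. Enabling feature: each ring oxygen sits on a benzylic carbon (C7) and is bonded to a CH2 (C9') carried by the ring-fusion carbon of the other half (C8'), so O7 and C9' are the ends of a five-atom chain whose last two carbons can be a 2,2-disubstituted oxirane; the latent twofold axis through the midpoint of C8–C8' lets one event close both rings.
5. Stereochemistry: C7 and C7' from two catalyst-controlled alkynylations; C8 and C8' from matched Sharpless epoxidation (erythro); the ring closures occur at CH2 only; C8'–H from radical reduction under cis-ring-fusion control.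

Key step: step 7

Locants: lignan numbering; C7/C7' are the benzylic carbons, C8/C8' the ring-fusion carbons, C9/C9' the ring CH2 groups; in the target C8 carries OH and C8' carries H.

Assumption: the (S,S) hand of the ProPhenol ligand is taken to direct the alkynylzinc to the Si face of the aryl aldehyde; if the sense of induction is the reverse, the (R,R) ligand is used in steps 2 and 4 and nothing else changes.

**Route**

Step 1
Reactants: 1 syringaldehyde
Product: 2 4-(benzyloxy)-3,5-dimethoxybenzaldehyde
Conditions: BnBr, K2CO3, DMF, 60 °C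
Reagents that add atoms: benzyl bromide, BrCc1ccccc1
Why: Williamson ether synthesis (SN2 of the phenoxide on benzyl bromide); the benzyl ether should survive the organozinc, alkoxide and radical steps and is removable by hydrogenolysis at the end.

Step 2
Reactants: 2 4-(benzyloxy)-3,5-dimethoxybenzaldehyde; 3 ethynyltrimethylsilane
Product: 4 (R)-1-[4-(benzyloxy)-3,5-dimethoxyphenyl]-3-(trimethylsilyl)prop-2-yn-1-ol
Conditions: Me2Zn (2.9 equiv), 3 (2.8 equiv), (S,S)-ProPhenol (10 mol %), Ph3P=O (20 mol %), toluene, 0 °C; aqueous work-up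
Reagents that add atoms: none
Why: catalytic asymmetric alkynylation of an aryl aldehyde (dinuclear zinc–ProPhenol type); the chiral zinc complex should deliver the alkynylzinc to the Si face of the carbonyl and so set the first benzylic carbinol centre (R in 4).

Step 3
Reactants: 4 (R)-1-[4-(benzyloxy)-3,5-dimethoxyphenyl]-3-(trimethylsilyl)prop-2-yn-1-ol
Product: 5 (S)-1-[4-(benzyloxy)-3,5-dimethoxyphenyl]prop-2-yn-1-ol
Conditions: K2CO3 (cat.), MeOH, rt
Reagents that add atoms: none
Why: base-catalysed methanolysis of the C(sp)–Si bond (protodesilylation); the carbinol centre is untouched, and its descriptor becomes S only because ethynyl now ranks below aryl.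

Step 4
Reactants: 5 (S)-1-[4-(benzyloxy)-3,5-dimethoxyphenyl]prop-2-yn-1-ol; 2 4-(benzyloxy)-3,5-dimethoxybenzaldehyde
Product: 6 (1R,4R)-1,4-bis[4-(benzyloxy)-3,5-dimethoxyphenyl]but-2-yne-1,4-diol
Conditions: Me2Zn (3 equiv), 2 (1.3 equiv), (S,S)-ProPhenol (20 mol %), Ph3P=O (40 mol %), toluene, 0 °C to rt; aqueous work-up
Reagents that add atoms: none
Why: second catalyst-controlled asymmetric alkynylation with the same ligand hand (the propargylic hydroxyl is carried as its zinc alkoxide); it should set the second benzylic centre with the same spatial sense, and because both centres come from the same catalyst the minor stereoisomers should end up mainly as the separable meso diol.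

Step 5
Reactants: 6 (1R,4R)-1,4-bis[4-(benzyloxy)-3,5-dimethoxyphenyl]but-2-yne-1,4-diol; 7 ethylene
Product: 8 (1R,4R)-1,4-bis[4-(benzyloxy)-3,5-dimethoxyphenyl]-2,3-dimethylidenebutane-1,4-diol
Conditions: second-generation Grubbs catalyst RuCl2(=CHPh)(H2IMes)(PCy3) (10 mol %), ethylene (balloon), toluene, 80 °C
Reagents that add atoms: none
Why: ethylene–alkyne cross enyne metathesis; the ruthenium methylidene adds to the internal alkyne, the ruthenacyclobutene opens to a vinylcarbene and ethylene turns it over, so each alkyne carbon (C8, C8') should gain a methylidene carbon (C9, C9') without touching a stereocentre.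

Step 6
Reactants: 8 (1R,4R)-1,4-bis[4-(benzyloxy)-3,5-dimethoxyphenyl]-2,3-dimethylidenebutane-1,4-diol
Product: 10 (2S,2'S)-2,2'-bis{(R)-[4-(benzyloxy)-3,5-dimethoxyphenyl](hydroxy)methyl}-2,2'-bioxirane, via mono-epoxide 9 (not isolated)
Conditions: t-BuOOH (2.5 equiv), Ti(OiPr)4 (20 mol %), D-(−)-diisopropyl tartrate (24 mol %), 4 Å molecular sieves, CH2Cl2, −20 °C
Reagents that add atoms: tert-butyl hydroperoxide, CC(C)(C)OO
Why: twofold Sharpless asymmetric epoxidation of a 2-substituted secondary allylic alcohol in the matched (fast-reacting) sense; for each (R)-carbinol the D-tartrate catalyst should deliver oxygen to the alkene face anti to the aryl group (minimised 1,2-allylic strain), giving the erythro epoxy alcohol and setting C8 and C8' (both S), while stereoisomeric impurities of 8 are mismatched and should lag behind.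

Step 7
Reactants: 10 (2S,2'S)-2,2'-bis{(R)-[4-(benzyloxy)-3,5-dimethoxyphenyl](hydroxy)methyl}-2,2'-bioxirane
Product: 12 (7R,8S,7'R,8'S)-4,4'-bis(benzyloxy)-3,3',5,5'-tetramethoxy-7,9':7',9-diepoxylignane-8,8'-diol, via spiro-epoxide 11 (not isolated)
Conditions: t-BuOK (20 mol %), THF (0.02 M), 0 °C to 45 °C
Reagents that add atoms: none
Why: Catalytic tert-butoxide should generate a benzylic alkoxide whose oxygen (O7) attacks C9', the CH2 terminus of the oxirane on C8', in an intramolecular SN2 opening that forms the O7–C9' bond and ring A and releases the C8' tertiary alkoxide; proton transfer passes the charge on, O7' opens the second oxirane at C9 and ring B closes (11 to 12), the two closures being equivalent in C2-symmetric 10. The closest known reaction type is the base-mediated cyclisation of 3,4-epoxy alcohols to 3-hydroxytetrahydrofurans, here run twice in one operation and driven by the release of the strain of two oxiranes. Each ring closes in the 5-endo mode with respect to its oxirane (attack at the distal CH2, both oxirane carbons end up in the new ring), which should be feasible because the only alternative, 4-exo attack, would be an SN2 reaction at a fully substituted carbon leading to an oxetane. No new stereocentre is formed: substitution occurs only at the two CH2 groups, so C7 and C7' keep their configuration, the oxirane oxygens stay on C8 and C8' and become the two tertiary hydroxyls, and the erythro relationship from step 6 places both aryl groups on the convex (exo) face of a cis-fused bicycle. The step needs selectivity for this opening over Payne-type migration (a carbinol oxygen attacking its own neighbouring oxirane carbon) and over intermolecular opening; the first is secured by the quaternary nature of C8 and C8', the second by the aprotic medium, the hindered catalytic base and dilution.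

Step 8
Reactants: 12 (7R,8S,7'R,8'S)-4,4'-bis(benzyloxy)-3,3',5,5'-tetramethoxy-7,9':7',9-diepoxylignane-8,8'-diol
Product: 13 cyclic 8,8'-O-thiocarbonyl derivative (thionocarbonate) of 12
Conditions: 1,1'-thiocarbonyldiimidazole (1.5 equiv), DMAP (cat.), toluene, 110 °C
Reagents that add atoms: 1,1'-thiocarbonyldiimidazole, S=C(n1ccnc1)n1ccnc1
Why: cyclic thionocarbonate formation from a cis-vicinal diol (the first stage of Corey–Winter and Barton-type chemistry); tying both homotopic tertiary hydroxyls into one five-membered ring should ensure that exactly one C–O bond is activated for the radical step.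

Step 9
Reactants: 13 cyclic 8,8'-O-thiocarbonyl derivative (thionocarbonate) of 12
Product: 15 (7R,8S,7'S,8'R)-4,4'-bis(benzyloxy)-3,3',5,5'-tetramethoxy-7,9':7',9-diepoxylignan-8-ol, via stannyl thiocarbonate 14 (not isolated)
Conditions: Bu3SnH (2 equiv), AIBN (20 mol %), toluene, 110 °C; then H2O–THF, K2CO3 (cat.), rt
Reagents that add atoms: none
Why: Barton–McCombie-type deoxygenation of a cyclic thionocarbonate; the stannyl radical adds to sulfur, scission of one of the two homotopic C–O bonds gives the tertiary C8' radical, which should take hydrogen from Bu3SnH on the face that keeps the bicycle cis-fused (the trans-fused alternative is strongly strained), so C8'–H ends up cis to the C8 hydroxyl (C8' = R), and hydrolysis of 14 frees that hydroxyl.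

Step 10
Reactants: 15 (7R,8S,7'S,8'R)-4,4'-bis(benzyloxy)-3,3',5,5'-tetramethoxy-7,9':7',9-diepoxylignan-8-ol
Product: 16 8-hydroxysyringaresinol, (7R,8S,7'S,8'R)-3,3',5,5'-tetramethoxy-7,9':7',9-diepoxylignane-4,4',8-triol
Conditions: H2 (1 atm), 10% Pd/C, EtOAc–MeOH, rt
Reagents that add atoms: none
Why: hydrogenolysis of the two aryl benzyl ethers; these should cleave much faster than the ring benzylic C–O bonds, and the neutral medium avoids acid-induced epimerisation at C7 and C7'.

**Compound list**

1 | syringaldehyde (4-hydroxy-3,5-dimethoxybenzaldehyde) | COc1cc(C=O)cc(OC)c1O | starting material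
2 | 4-(benzyloxy)-3,5-dimethoxybenzaldehyde | COc1cc(C=O)cc(OC)c1OCc1ccccc1 | intermediate
3 | ethynyltrimethylsilane | C#C[Si](C)(C)C | starting material
4 | (R)-1-[4-(benzyloxy)-3,5-dimethoxyphenyl]-3-(trimethylsilyl)prop-2-yn-1-ol | COc1cc(cc(OC)c1OCc1ccccc1)[C@@H](O)C#C[Si](C)(C)C | intermediate
5 | (S)-1-[4-(benzyloxy)-3,5-dimethoxyphenyl]prop-2-yn-1-ol | COc1cc(cc(OC)c1OCc1ccccc1)[C@@H](O)C#C | intermediate
6 | (1R,4R)-1,4-bis[4-(benzyloxy)-3,5-dimethoxyphenyl]but-2-yne-1,4-diol | COc1cc(cc(OC)c1OCc1ccccc1)[C@@H](O)C#C[C@H](O)c1cc(OC)c(OCc2ccccc2)c(OC)c1 | intermediate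
7 | ethylene | C=C | starting material
8 | (1R,4R)-1,4-bis[4-(benzyloxy)-3,5-dimethoxyphenyl]-2,3-dimethylidenebutane-1,4-diol | COc1cc(cc(OC)c1OCc1ccccc1)[C@@H](O)C(=C)C(=C)[C@H](O)c1cc(OC)c(OCc2ccccc2)c(OC)c1 | intermediate
9 | mono-epoxide: (R)-[4-(benzyloxy)-3,5-dimethoxyphenyl]{(S)-2-[(R)-3-[4-(benzyloxy)-3,5-dimethoxyphenyl]-3-hydroxyprop-1-en-2-yl]oxiran-2-yl}methanol | COc1cc(cc(OC)c1OCc1ccccc1)[C@@H](O)[C@@]1(CO1)C(=C)[C@H](O)c1cc(OC)c(OCc2ccccc2)c(OC)c1 | intermediate
10 | (2S,2'S)-2,2'-bis{(R)-[4-(benzyloxy)-3,5-dimethoxyphenyl](hydroxy)methyl}-2,2'-bioxirane | COc1cc(cc(OC)c1OCc1ccccc1)[C@@H](O)[C@@]1(CO1)[C@]2(CO2)[C@H](O)c1cc(OC)c(OCc3ccccc3)c(OC)c1 | intermediate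
11 | spiro-epoxide (one ring closed): (3S,4R,7S)-4-[4-(benzyloxy)-3,5-dimethoxyphenyl]-7-{(R)-[4-(benzyloxy)-3,5-dimethoxyphenyl](hydroxy)methyl}-1,5-dioxaspiro[2.4]heptan-7-ol | COc1cc(cc(OC)c1OCc1ccccc1)[C@H]1OC[C@](O)([C@H](O)c2cc(OC)c(OCc3ccccc3)c(OC)c2)[C@]12CO2 | intermediate
12 | (7R,8S,7'R,8'S)-4,4'-bis(benzyloxy)-3,3',5,5'-tetramethoxy-7,9':7',9-diepoxylignane-8,8'-diol (both aryl groups exo, cis ring fusion) | COc1cc(cc(OC)c1OCc1ccccc1)[C@H]1OC[C@]2(O)[C@@H](c3cc(OC)c(OCc4ccccc4)c(OC)c3)OC[C@]12O | intermediate
13 | cyclic 8,8'-O-thiocarbonyl derivative (thionocarbonate) of 12 | COc1cc(cc(OC)c1OCc1ccccc1)[C@H]1OC[C@]2(OC(=S)O4)[C@@H](c3cc(OC)c(OCc5ccccc5)c(OC)c3)OC[C@]124 | intermediate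
14 | stannyl thiocarbonate: O-(C8) S-(tributylstannyl) thiocarbonate of 15 | COc1cc(cc(OC)c1OCc1ccccc1)[C@H]1OC[C@]2(OC(=O)S[Sn](CCCC)(CCCC)CCCC)[C@@H](c3cc(OC)c(OCc4ccccc4)c(OC)c3)OC[C@H]12 | intermediate
15 | (7R,8S,7'S,8'R)-4,4'-bis(benzyloxy)-3,3',5,5'-tetramethoxy-7,9':7',9-diepoxylignan-8-ol | COc1cc(cc(OC)c1OCc1ccccc1)[C@H]1OC[C@]2(O)[C@@H](c3cc(OC)c(OCc4ccccc4)c(OC)c3)OC[C@H]12 | intermediate
16 | 8-hydroxysyringaresinol, (7R,8S,7'S,8'R)-3,3',5,5'-tetramethoxy-7,9':7',9-diepoxylignane-4,4',8-triol | COc1cc([C@H]2OC[C@]3(O)[C@@H](c4cc(OC)c(O)c(OC)c4)OC[C@H]23)cc(OC)c1O | target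

**Step count and risks**

Total step count: 10. Longest linear sequence: 10 steps (1, 2, 4, 5, 6, 8, 10, 12, 13, 15, 16; aldehyde 2 enters twice).

Steps most likely to fail:

Step 5. The metathesis may stall because the hindered internal alkyne is slow to form the ruthenium vinylcarbene, because the free propargylic hydroxyls chelate the catalyst, or because the benzylic propargylic carbinols undergo redox isomerisation at 80 °C. Fallback, setting out from 5 and returning at 8: hydrostannation of the terminal alkyne of 5 with Bu3SnH and catalytic Mo(CO)3(CNt-Bu)3 (internal, alpha-selective for propargylic alcohols) should give (R)-1-[4-(benzyloxy)-3,5-dimethoxyphenyl]-2-(tributylstannyl)prop-2-en-1-ol F1. Oxidative homocoupling of this alkenylstannane with CuCl2 in DMF then joins C8 to C8' and gives 8, so that steps 4 and 5 are both bypassed and the C8–C8' bond is made by alkenyl–alkenyl coupling instead of alkynylation and metathesis.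

Step 7. The 5-endo oxirane opening may be too slow on stereoelectronic grounds, so that oxirane migration and oligomerisation take over. Fallback, setting out from 8 and returning at 12, in which the O–CH2 bonds are made at the carbonyl oxidation level:
- Upjohn dihydroxylation (OsO4 cat., NMO, acetone–H2O) of both 1,1-disubstituted alkenes, anti to the allylic hydroxyl (the same erythro sense as step 6), should give (1R,2S,3S,4R)-1,4-bis[4-(benzyloxy)-3,5-dimethoxyphenyl]-2,3-bis(hydroxymethyl)butane-1,2,3,4-tetrol F2.
- Aerobic oxidation selective for primary alcohols (Cu(MeCN)4OTf, 2,2'-bipyridine, TEMPO, N-methylimidazole, air, MeCN) converts the two CH2OH groups to aldehydes; each is captured by the benzylic hydroxyl four atoms away (5-exo-trig addition, no oxirane constraint) and oxidised on to the bis-gamma-lactone F3.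
- i-Bu2AlH at −78 °C gives the bis-lactol F4, and Et3SiH with BF3·OEt2 at −78 °C reduces both lactols to the cyclic ethers of 12.

Step 9. The cyclic thionocarbonate may not form on the hindered ditertiary diol, or the intermediate radical may fragment toward the C8=C8' alkene instead of being reduced. Fallback, setting out from 12 and returning at 15:
- Mono-acylation with methyl chlorooxoacetate (1.05 equiv, DMAP, CH2Cl2, 0 °C; the hydroxyls are homotopic and the second acylation is slowed by the first) gives the methyl oxalate F5.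
- CsOH in THF–H2O gives the cesium oxalate F6.
- Irradiation (blue LED) with [Ir(dF(CF3)ppy)2(dtbbpy)]PF6 and a thiol hydrogen-atom donor in wet DME oxidises the oxalate, two CO2 are lost, and the same tertiary C8' radical as in step 9 is reduced under the same cis-fusion control to 15.

**Further compounds**

F1 | step 5 | (R)-1-[4-(benzyloxy)-3,5-dimethoxyphenyl]-2-(tributylstannyl)prop-2-en-1-ol | COc1cc(cc(OC)c1OCc1ccccc1)[C@@H](O)C(=C)[Sn](CCCC)(CCCC)CCCC
F2 | step 7 | (1R,2S,3S,4R)-1,4-bis[4-(benzyloxy)-3,5-dimethoxyphenyl]-2,3-bis(hydroxymethyl)butane-1,2,3,4-tetrol | COc1cc(cc(OC)c1OCc1ccccc1)[C@@H](O)[C@@](O)(CO)[C@](O)(CO)[C@H](O)c1cc(OC)c(OCc2ccccc2)c(OC)c1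
F3 | step 7 | bis-gamma-lactone: 9,9'-dioxo derivative of 12 | COc1cc(cc(OC)c1OCc1ccccc1)[C@H]1OC(=O)[C@]2(O)[C@@H](c3cc(OC)c(OCc4ccccc4)c(OC)c3)OC(=O)[C@]12O
F4 | step 7 | bis-lactol: 9,9'-dihydroxy derivative of 12 (anomeric mixture) | COc1cc(cc(OC)c1OCc1ccccc1)[C@H]1OC(O)[C@]2(O)[C@@H](c3cc(OC)c(OCc4ccccc4)c(OC)c3)OC(O)[C@]12O
F5 | step 9 | mono(methyl oxalate) of 12 | COc1cc(cc(OC)c1OCc1ccccc1)[C@H]1OC[C@]2(O)[C@@H](c3cc(OC)c(OCc4ccccc4)c(OC)c3)OC[C@]12OC(=O)C(=O)OC
F6 | step 9 | cesium mono-oxalate of 12 | COc1cc(cc(OC)c1OCc1ccccc1)[C@H]1OC[C@]2(O)[C@@H](c3cc(OC)c(OCc4ccccc4)c(OC)c3)OC[C@]12OC(=O)C(=O)[O-].[Cs+]
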